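**Retrosynthetic overview** (daucane numbering of the target: C1 quaternary C–Me, C2 O-angeloyl, C4 carbinol, C5 ring-fusion CH, C6 O-aroyl, C8=C9 alkene)
1. Target 18 ⇐ acylation of the C6 hydroxyl of bicyclic diol mono-angelate 16; the two esters are told apart by order (angelate on C2 early, aroyl on C6 last).
2. The seven-membered ring is formed last, by ring-closing metathesis (C8=C9) of cyclopentane 15; the C6 carbinol comes from reagent-controlled methallylboration of aldehyde 14.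
3. The C4 carbinol comes from isopropylcerium addition to cyclopentanone 12; the C2 carbinol from substrate-controlled reduction of ketone 7.
4. Key disconnection: the C5–C6 bond, made by 1,4-addition of the formyl anion equivalent LiCH(SPh)2 to enone 3 (enone β-carbon and formyl carbon are both normally electrophilic), with allylation of the enolate in the same flask to set the C1 quaternary centre.
5. The five-membered ring is present from the start as (R)-4-silyloxycyclopentenone 1; its C4 stereocentre relays all chirality and is later erased and rebuilt.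

Assumption: compound 1 (a prostaglandin building block), bis(phenylthio)methane, angelic anhydride, (−)-Ipc2BOMe and 4-acetoxybenzoyl chloride are bought.

**Step 1**
Reactants: 1 (R)-4-[(tert-butyldimethylsilyl)oxy]cyclopent-2-en-1-one
Product: 2 (R)-4-[(tert-butyldimethylsilyl)oxy]-2-iodocyclopent-2-en-1-one
Conditions: I2, pyridine/CH2Cl2 (1:1), 0 °C → rt
Reagents that add atoms: iodine, II
Why: Johnson α-iodination of an enone (pyridine conjugate addition, iodination, elimination) puts iodine on the α-carbon without touching the C4 stereocentre.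

**Step 2**
Reactants: 2 (R)-4-[(tert-butyldimethylsilyl)oxy]-2-iodocyclopent-2-en-1-one
Product: 3 (R)-4-[(tert-butyldimethylsilyl)oxy]-2-methylcyclopent-2-en-1-one
Conditions: MeZnCl, Pd(PPh3)4 (5 mol %), THF, rt
Reagents that add atoms: methylzinc chloride, C[Zn]Cl
Why: Negishi cross-coupling of the α-iodoenone runs at room temperature under neutral conditions, so the β-silyloxy enone neither eliminates nor racemises.

**Step 3** (key step)
Reactants: 3 (R)-4-[(tert-butyldimethylsilyl)oxy]-2-methylcyclopent-2-en-1-one; 4 bis(phenylthio)methane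
Product: 7 (2R,3R,4R)-2-allyl-3-[bis(phenylthio)methyl]-4-[(tert-butyldimethylsilyl)oxy]-2-methylcyclopentan-1-one, via lithium bis(phenylthio)methanide 5 (not isolated), via lithium enolate 6 (not isolated)
Conditions: 4, n-BuLi, THF, 0 °C; HMPA (3 equiv), −78 °C; add 3, −78 °C; allyl bromide, −78 → −30 °C; NH4Cl
Reagents that add atoms: allyl bromide, C=CCBr
Why: Corey–Seebach-type umpolung in a conjugate addition–enolate alkylation three-component coupling: the sulfur-stabilised formyl anion equivalent, a solvent-separated ion pair in THF/HMPA, adds 1,4 anti to the C4 silyloxy group (sets C5), and the tetrasubstituted lithium enolate is C-allylated anti to the new CH(SPh)2 group (sets quaternary C1, methyl cis to the side chain).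

**Step 4**
Reactants: 7 (2R,3R,4R)-2-allyl-3-[bis(phenylthio)methyl]-4-[(tert-butyldimethylsilyl)oxy]-2-methylcyclopentan-1-one
Product: 8 (1R,2R,3R,4R)-2-allyl-3-[bis(phenylthio)methyl]-4-[(tert-butyldimethylsilyl)oxy]-2-methylcyclopentan-1-ol
Conditions: L-Selectride, THF, −78 → −40 °C; H2O
Reagents that add atoms: none
Why: Substrate-controlled reduction with a bulky hydride: with the trans C4/C5 substituents pseudo-equatorial the C1 methyl is pseudo-axial, so hydride enters anti to it (as in 17-keto steroid reductions) and the C2 hydroxyl ends up cis to the methyl (2R in target numbering).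

**Step 5**
Reactants: 8 (1R,2R,3R,4R)-2-allyl-3-[bis(phenylthio)methyl]-4-[(tert-butyldimethylsilyl)oxy]-2-methylcyclopentan-1-ol
Product: 10 (1R,2R,3R,4R)-2-allyl-3-[bis(phenylthio)methyl]-4-[(tert-butyldimethylsilyl)oxy]-2-methylcyclopentyl (2Z)-2-methylbut-2-enoate, via lithium alkoxide 9 (not isolated)
Conditions: LiHMDS, THF, −78 °C; angelic anhydride, −78 → 0 °C
Reagents that add atoms: angelic anhydride, C/C=C(/C)C(=O)OC(=O)/C(C)=C\C
Why: O-acylation of the pre-formed lithium alkoxide by the anhydride (nucleophilic acyl substitution, no DMAP and no acyl chloride) gives the angelate without Z→E isomerisation to the tiglate.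

**Step 6**
Reactants: 10 (1R,2R,3R,4R)-2-allyl-3-[bis(phenylthio)methyl]-4-[(tert-butyldimethylsilyl)oxy]-2-methylcyclopentyl (2Z)-2-methylbut-2-enoate
Product: 11 (1R,2R,3R,4R)-2-allyl-3-[bis(phenylthio)methyl]-4-hydroxy-2-methylcyclopentyl (2Z)-2-methylbut-2-enoate
Conditions: HF·pyridine, pyridine/THF, 0 °C → rt
Reagents that add atoms: none
Why: Fluoride desilylation cleaves the secondary TBS ether while angelate, dithioacetal and alkene are inert, and the trans relation of the new hydroxyl to the ester rules out acyl migration.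

**Step 7**
Reactants: 11 (1R,2R,3R,4R)-2-allyl-3-[bis(phenylthio)methyl]-4-hydroxy-2-methylcyclopentyl (2Z)-2-methylbut-2-enoate
Product: 12 (1R,2R,3R)-2-allyl-3-[bis(phenylthio)methyl]-2-methyl-4-oxocyclopentyl (2Z)-2-methylbut-2-enoate
Conditions: Dess–Martin periodinane, NaHCO3, CH2Cl2, 0 °C → rt
Reagents that add atoms: none
Why: Dess–Martin oxidation under non-basic buffered conditions gives the cyclopentanone without β-elimination of the angelate or oxidation of the aryl thioethers, and erases the relay stereocentre at C4.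

**Step 8**
Reactants: 12 (1R,2R,3R)-2-allyl-3-[bis(phenylthio)methyl]-2-methyl-4-oxocyclopentyl (2Z)-2-methylbut-2-enoate
Product: 13 (1R,2R,3R,4R)-2-allyl-3-[bis(phenylthio)methyl]-4-hydroxy-2-methyl-4-(propan-2-yl)cyclopentyl (2Z)-2-methylbut-2-enoate
Conditions: iPrMgCl, CeCl3, THF, −78 °C; quench at −78 °C
Reagents that add atoms: isopropylmagnesium chloride, CC(C)[Mg]Cl
Why: Imamoto organocerium 1,2-addition: the weakly basic isopropylcerium reagent adds to the ketone at −78 °C faster than it enolises it or attacks the hindered ester, from the face anti to the adjacent CH(SPh)2 group and the pseudo-axial C1 methyl, so the C4 hydroxyl is cis to the C5 side chain (4R).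

**Step 9**
Reactants: 13 (1R,2R,3R,4R)-2-allyl-3-[bis(phenylthio)methyl]-4-hydroxy-2-methyl-4-(propan-2-yl)cyclopentyl (2Z)-2-methylbut-2-enoate
Product: 14 (1R,2R,3R,4R)-2-allyl-3-formyl-4-hydroxy-2-methyl-4-(propan-2-yl)cyclopentyl (2Z)-2-methylbut-2-enoate
Conditions: HgCl2, CaCO3, MeCN/H2O (4:1), rt
Reagents that add atoms: water, O
Why: Thiophilic Hg(II)-assisted hydrolysis of the S,S-acetal under carbonate buffer unmasks the formyl group without epimerising C5 or touching the alkene and esters.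

**Step 10**
Reactants: 14 (1R,2R,3R,4R)-2-allyl-3-formyl-4-hydroxy-2-methyl-4-(propan-2-yl)cyclopentyl (2Z)-2-methylbut-2-enoate
Product: 15 (1R,2R,3S,4R)-2-allyl-4-hydroxy-3-[(1S)-1-hydroxy-3-methylbut-3-en-1-yl]-2-methyl-4-(propan-2-yl)cyclopentyl (2Z)-2-methylbut-2-enoate
Conditions: (−)-Ipc2BOMe [from (+)-α-pinene], 2-methylallylmagnesium chloride, Et2O, −78 → 0 °C; then 14, −78 °C; H2O2, pH 7 buffer, MeOH
Reagents that add atoms: 2-methylallylmagnesium chloride, CC(=C)C[Mg]Cl (transferred through the allylborane made in the flask)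
Why: Brown asymmetric allylboration: the chair transition state of the Ipc2B(2-methylallyl) reagent delivers the methallyl group to the Si face of the aldehyde under reagent control, setting C6 as S, while ester and tertiary alcohol are inert.

**Step 11**
Reactants: 15 (1R,2R,3S,4R)-2-allyl-4-hydroxy-3-[(1S)-1-hydroxy-3-methylbut-3-en-1-yl]-2-methyl-4-(propan-2-yl)cyclopentyl (2Z)-2-methylbut-2-enoate
Product: 16 (1R,3R,3aS,4S,8aR)-3,4-dihydroxy-6,8a-dimethyl-3-(propan-2-yl)-1,2,3,3a,4,5,8,8a-octahydroazulen-1-yl (2Z)-2-methylbut-2-enoate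
Conditions: Grubbs II (5 mol %), CH2Cl2 (5 mM), 40 °C
Reagents that add atoms: none
Why: Ring-closing metathesis of the allyl group onto the 1,1-disubstituted methallyl alkene closes the seven-membered ring as the trisubstituted C8=C9 olefin, the trans ring fusion being already fixed by the trans C1/C5 substituents.

**Step 12**
Reactants: 16 (1R,3R,3aS,4S,8aR)-3,4-dihydroxy-6,8a-dimethyl-3-(propan-2-yl)-1,2,3,3a,4,5,8,8a-octahydroazulen-1-yl (2Z)-2-methylbut-2-enoate
Product: 18 (1R,3R,3aS,4S,8aR)-3-hydroxy-6,8a-dimethyl-1-{[(2Z)-2-methylbut-2-enoyl]oxy}-3-(propan-2-yl)-1,2,3,3a,4,5,8,8a-octahydroazulen-4-yl 4-hydroxybenzoate, via 4-acetoxybenzoate ester 17 (not isolated)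
Conditions: 4-acetoxybenzoyl chloride, Et3N, DMAP (cat.), CH2Cl2, 0 °C → rt; then NH4OAc, MeOH/H2O (4:1), rt
Reagents that add atoms: 4-acetoxybenzoyl chloride, CC(=O)Oc1ccc(cc1)C(Cl)=O
Why: DMAP-catalysed acylation occurs only at the secondary C6 hydroxyl (the C4 hydroxyl is tertiary), and the phenolic acetate is then removed by ammonium acetate-mediated methanolysis, which is selective for aryl acetates over the benzoate and angelate esters.

**Compound list**
1 | (R)-4-[(tert-butyldimethylsilyl)oxy]cyclopent-2-en-1-one | O=C1C=C[C@H](O[Si](C)(C)C(C)(C)C)C1 | starting material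
2 | (R)-4-[(tert-butyldimethylsilyl)oxy]-2-iodocyclopent-2-en-1-one | O=C1C(I)=C[C@H](O[Si](C)(C)C(C)(C)C)C1 | intermediate
3 | (R)-4-[(tert-butyldimethylsilyl)oxy]-2-methylcyclopent-2-en-1-one | O=C1C(C)=C[C@H](O[Si](C)(C)C(C)(C)C)C1 | intermediate
4 | bis(phenylthio)methane | C(Sc1ccccc1)Sc1ccccc1 | starting material
5 | lithium bis(phenylthio)methanide | [Li]C(Sc1ccccc1)Sc1ccccc1 | intermediate
6 | lithium (3R,4R)-3-[bis(phenylthio)methyl]-4-[(tert-butyldimethylsilyl)oxy]-2-methylcyclopent-1-en-1-olate | [Li]OC1=C(C)[C@@H](C(Sc2ccccc2)Sc2ccccc2)[C@H](O[Si](C)(C)C(C)(C)C)C1 | intermediate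
7 | (2R,3R,4R)-2-allyl-3-[bis(phenylthio)methyl]-4-[(tert-butyldimethylsilyl)oxy]-2-methylcyclopentan-1-one | O=C1C[C@@H](O[Si](C)(C)C(C)(C)C)[C@H](C(Sc2ccccc2)Sc2ccccc2)[C@@]1(C)CC=C | intermediate
8 | (1R,2R,3R,4R)-2-allyl-3-[bis(phenylthio)methyl]-4-[(tert-butyldimethylsilyl)oxy]-2-methylcyclopentan-1-ol | O[C@@H]1C[C@@H](O[Si](C)(C)C(C)(C)C)[C@H](C(Sc2ccccc2)Sc2ccccc2)[C@@]1(C)CC=C | intermediate
9 | lithium alkoxide of 8 | [Li]O[C@@H]1C[C@@H](O[Si](C)(C)C(C)(C)C)[C@H](C(Sc2ccccc2)Sc2ccccc2)[C@@]1(C)CC=C | intermediate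
10 | (1R,2R,3R,4R)-2-allyl-3-[bis(phenylthio)methyl]-4-[(tert-butyldimethylsilyl)oxy]-2-methylcyclopentyl (2Z)-2-methylbut-2-enoate | C/C=C(/C)C(=O)O[C@@H]1C[C@@H](O[Si](C)(C)C(C)(C)C)[C@H](C(Sc2ccccc2)Sc2ccccc2)[C@@]1(C)CC=C | intermediate
11 | (1R,2R,3R,4R)-2-allyl-3-[bis(phenylthio)methyl]-4-hydroxy-2-methylcyclopentyl (2Z)-2-methylbut-2-enoate | C/C=C(/C)C(=O)O[C@@H]1C[C@@H](O)[C@H](C(Sc2ccccc2)Sc2ccccc2)[C@@]1(C)CC=C | intermediate
12 | (1R,2R,3R)-2-allyl-3-[bis(phenylthio)methyl]-2-methyl-4-oxocyclopentyl (2Z)-2-methylbut-2-enoate | C/C=C(/C)C(=O)O[C@@H]1CC(=O)[C@H](C(Sc2ccccc2)Sc2ccccc2)[C@@]1(C)CC=C | intermediate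
13 | (1R,2R,3R,4R)-2-allyl-3-[bis(phenylthio)methyl]-4-hydroxy-2-methyl-4-(propan-2-yl)cyclopentyl (2Z)-2-methylbut-2-enoate | C/C=C(/C)C(=O)O[C@@H]1C[C@@](O)(C(C)C)[C@H](C(Sc2ccccc2)Sc2ccccc2)[C@@]1(C)CC=C | intermediate
14 | (1R,2R,3R,4R)-2-allyl-3-formyl-4-hydroxy-2-methyl-4-(propan-2-yl)cyclopentyl (2Z)-2-methylbut-2-enoate | C/C=C(/C)C(=O)O[C@@H]1C[C@@](O)(C(C)C)[C@H](C=O)[C@@]1(C)CC=C | intermediate
15 | (1R,2R,3S,4R)-2-allyl-4-hydroxy-3-[(1S)-1-hydroxy-3-methylbut-3-en-1-yl]-2-methyl-4-(propan-2-yl)cyclopentyl (2Z)-2-methylbut-2-enoate | C/C=C(/C)C(=O)O[C@@H]1C[C@@](O)(C(C)C)[C@H]([C@@H](O)CC(C)=C)[C@@]1(C)CC=C | intermediate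
16 | (1R,3R,3aS,4S,8aR)-3,4-dihydroxy-6,8a-dimethyl-3-(propan-2-yl)-1,2,3,3a,4,5,8,8a-octahydroazulen-1-yl (2Z)-2-methylbut-2-enoate | C/C=C(/C)C(=O)O[C@@H]1C[C@@](O)(C(C)C)[C@@H]2[C@@H](O)CC(C)=CC[C@]21C | intermediate
17 | (1R,3R,3aS,4S,8aR)-3-hydroxy-6,8a-dimethyl-1-{[(2Z)-2-methylbut-2-enoyl]oxy}-3-(propan-2-yl)-1,2,3,3a,4,5,8,8a-octahydroazulen-4-yl 4-acetoxybenzoate | C/C=C(/C)C(=O)O[C@@H]1C[C@@](O)(C(C)C)[C@@H]2[C@@H](OC(=O)c3ccc(OC(C)=O)cc3)CC(C)=CC[C@]21C | intermediate
18 | (1R,3R,3aS,4S,8aR)-3-hydroxy-6,8a-dimethyl-1-{[(2Z)-2-methylbut-2-enoyl]oxy}-3-(propan-2-yl)-1,2,3,3a,4,5,8,8a-octahydroazulen-4-yl 4-hydroxybenzoate (CNP0188626.1) | C/C=C(/C)C(=O)O[C@@H]1C[C@@](O)(C(C)C)[C@@H]2[C@@H](OC(=O)c3ccc(O)cc3)CC(C)=CC[C@]21C | target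

**Total step count:** 12. **Longest linear sequence:** 12 steps (1 → 18).

**Steps most likely to fail, with fallbacks**

(a) The key coupling, step 3. Risks are 1,2-addition, proton transfer followed by β-elimination of the silyloxy group, and slow C-allylation of the hindered tetrasubstituted enolate. Fallback: set out again from enone 3 and anion 5, but trap the conjugate-addition enolate with TMSCl/Et3N and isolate the trimethylsilyl enol ether F1. Then build the quaternary centre without a free enolate by Tsuji allylation (allyl methyl carbonate, Pd2(dba)3, dppe, THF, 60 °C; attack on the π-allyl anti to the CH(SPh)2 group). This returns to ketone 7.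

(b) The isopropyl addition, step 8. Risks are attack on the angelate, β-elimination of the acyloxy group from ketone 12, and acyl migration to the new cis tertiary alkoxide. Fallback: set out from alcohol 8 and postpone the ester. TIPSOTf/2,6-lutidine gives the bis-silyl ether F2; CSA/MeOH at 0 °C cleaves only the less hindered secondary TBS ether to give alcohol F3; Dess–Martin oxidation gives β-silyloxy ketone F4; iPrMgCl/CeCl3 gives tertiary alcohol F5; TBAF gives diol F6; LiHMDS (1 equiv)/angelic anhydride acylates only the secondary hydroxyl. This returns to 13.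

(c) The methallylboration, step 10. Risks are low reactivity of the doubly neopentyl aldehyde and a substrate bias that opposes the reagent. Fallback: set out from aldehyde 14 with a robust but unselective indium Barbier reaction (3-bromo-2-methylpropene, In, THF/H2O), which gives 15 mixed with its C6 epimer F7. Oxidise the mixture (Dess–Martin, NaHCO3) to the single β,γ-unsaturated ketone F8 and reduce it with (R)-Me-CBS/catecholborane (large group = ring CH, small group = CH2). This returns to 15.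

**Further compounds**
F1 | step 3 | {[(3R,4R)-3-[bis(phenylthio)methyl]-4-[(tert-butyldimethylsilyl)oxy]-2-methylcyclopent-1-en-1-yl]oxy}trimethylsilane | C[Si](C)(C)OC1=C(C)[C@@H](C(Sc2ccccc2)Sc2ccccc2)[C@H](O[Si](C)(C)C(C)(C)C)C1
F2 | step 8 | O-triisopropylsilyl ether of 8 | CC(C)[Si](C(C)C)(C(C)C)O[C@@H]1C[C@@H](O[Si](C)(C)C(C)(C)C)[C@H](C(Sc2ccccc2)Sc2ccccc2)[C@@]1(C)CC=C
F3 | step 8 | (1R,2R,3R,4R)-3-allyl-2-[bis(phenylthio)methyl]-3-methyl-4-[(triisopropylsilyl)oxy]cyclopentan-1-ol | CC(C)[Si](C(C)C)(C(C)C)O[C@@H]1C[C@@H](O)[C@H](C(Sc2ccccc2)Sc2ccccc2)[C@@]1(C)CC=C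
F4 | step 8 | (2R,3R,4R)-3-allyl-2-[bis(phenylthio)methyl]-3-methyl-4-[(triisopropylsilyl)oxy]cyclopentan-1-one | CC(C)[Si](C(C)C)(C(C)C)O[C@@H]1CC(=O)[C@H](C(Sc2ccccc2)Sc2ccccc2)[C@@]1(C)CC=C
F5 | step 8 | (1R,2R,3R,4R)-3-allyl-2-[bis(phenylthio)methyl]-3-methyl-1-(propan-2-yl)-4-[(triisopropylsilyl)oxy]cyclopentan-1-ol | CC(C)[Si](C(C)C)(C(C)C)O[C@@H]1C[C@@](O)(C(C)C)[C@H](C(Sc2ccccc2)Sc2ccccc2)[C@@]1(C)CC=C
F6 | step 8 | (1R,3R,4R,5R)-5-allyl-4-[bis(phenylthio)methyl]-5-methyl-3-(propan-2-yl)cyclopentane-1,3-diol | O[C@@H]1C[C@@](O)(C(C)C)[C@H](C(Sc2ccccc2)Sc2ccccc2)[C@@]1(C)CC=C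
F7 | step 10 | (1R,2R,3S,4R)-2-allyl-4-hydroxy-3-[(1R)-1-hydroxy-3-methylbut-3-en-1-yl]-2-methyl-4-(propan-2-yl)cyclopentyl (2Z)-2-methylbut-2-enoate | C/C=C(/C)C(=O)O[C@@H]1C[C@@](O)(C(C)C)[C@H]([C@H](O)CC(C)=C)[C@@]1(C)CC=C
F8 | step 10 | (1R,2R,3R,4R)-2-allyl-4-hydroxy-2-methyl-3-(3-methylbut-3-enoyl)-4-(propan-2-yl)cyclopentyl (2Z)-2-methylbut-2-enoate | C/C=C(/C)C(=O)O[C@@H]1C[C@@](O)(C(C)C)[C@H](C(=O)CC(C)=C)[C@@]1(C)CC=C
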